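All runs are simulated with constants of no real substance, and the scatter is random.

Slowness is my first question: has the north-east flask at 37 °C stopped moving when I look at 80 min, or is it only crawling?

all flasks: substrate 0.050 M; free enzyme 0.08 mol%
- north-east: temperature 37 °C; the very flask that is asked about, followed so far
- south: temperature 32 °C; run made earlier
- flask: temperature 37 °C; time 80 min

| run | time / min | target / % | substrate / % |
|---|---|---|---|
| north-east | 5.00 | 31.8 | 67.6 |
| north-east | 12.0 | 70.9 | 24.7 |
| north-east | 30.0 | 35.1 | 0 |
| north-east | 60.0 | 25.0 | 0.5 |
| south | 5.00 | 20.2 | 79.6 |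
| south | 12.0 | 47.0 | 50.6 |
| south | 30.0 | 62.9 | 0 |
| south | 60.0 | 23.6 | 0.9 |

(standard deviation of a reading: 0.5 percentage points)

- eta: at 80 min add free enzyme, 50.0 % of the amount charged, then wait 2.5 h
- alpha: change nothing and wait 2.5 h more
- gamma: at 80 min take out 90 % of the target then present, then wait 2.5 h
- epsilon: at 80 min raise the temperature by 10 K, then wait 2.5 h

- target, in percent of the substrate first charged, at 80 min
- the option that brings most further target ("none" if no option brings more than 2 percentage points) (eta / alpha / gamma / epsilon / none)
- target present, with what was taken out counted in, in percent of the substrate first charged, after eta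
- target present, with what was taken out counted in, in percent of the substrate first charged, after gamma

I solve the run at both ends and join them. At the early end, the substrate falls from 67.6 % at 5.00 min to 24.7 % at 12.0 min, and that line, carried on, reaches zero at 16.0 min.

At the late end, target drops to 25.0 % at 60.0 min, and the south run, still at 62.9 % at 30.0 min, reaches 23.6 %. Two runs so far apart on the way and so close at the end suggest a two-way step, with target turning into a partner and back. So I carry one quantity, the rest share 25.0 %: the part of the pool in the flask that stands as target once both directions balance. This is thermodynamic control, and it is a reading with its scatter.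

To join the ends, I count the pool as target at 16.0 min. The gap above the rest share then shrinks to 10 percentage points by 30.0 min, which gives a half-life of 4.83 min. The 50.0 min from that reading to 80 min are long against this half-life, and the north-east run already reads 25.0 % at 60.0 min, so I say 25.0 % at 80 min. My weak point is that this half-life comes from one early stretch and I have no reading of the enzyme itself, so the approach may slow later.

More enzyme speeds both directions, so eta and alpha stay at 25.0 %. Gamma takes out 22.5 % and leaves a pool of 77.5 %, whose rest share is 19.4 %, so the total is 41.9 %. For epsilon, the gap between the runs, scaled to 10 K, suggests 2.8 points, which is less than gamma's 17 points.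

The forecast gives 25 % now, 25 % after eta and 41.9 % after gamma, with gamma best, reading the tail as “enzyme-catalysed equilibrium with a product”.

The flask gives 25.2 % at 80 min, 25.0 % after eta and 40.9 % after gamma. The gains are −0.17 points for eta, −0.15 points for alpha, 16 points for gamma and 3.8 points for epsilon, so the best option is gamma.

    complex → free enzyme + target (k = 85.0 min⁻¹, Ea = 75.0 kJ mol⁻¹)
    free enzyme → spent catalyst (k = 0.0150 min⁻¹, Ea = 93.0 kJ mol⁻¹)
    free enzyme → unfolded enzyme (k = 0.00250 min⁻¹, Ea = 284 kJ mol⁻¹)
    target + free enzyme ⇌ isomer of the product + free enzyme, rate k4*[free enzyme]*[target] forward; the back reaction follows from the equilibrium constant (K = 3.00, k = 3000 M⁻¹ min⁻¹, Ea = 36.0 kJ mol⁻¹, ΔH = −31.0 kJ mol⁻¹)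
    substrate + free enzyme ⇌ complex (K = 700 M⁻¹, k = 1.30 × 10⁵ M⁻¹ min⁻¹, Ea = 42.0 kJ mol⁻¹, ΔH = −45.0 kJ mol⁻¹)
    (constants at 37 °C)

At 8.00 min complex holds 91.4 % of the catalyst, with substrate at 48.7 %, and target is made 14.1 times faster than it is used up. By 40.0 min substrate stands at 0 % and free enzyme at 64.4 %, and target runs to and from isomer of the product until 25.2 % faces 74.8 % at 80.0 min. After gamma, target in the flask is 23.6 % of the pool left, against the rest share of 25.0 %. The flask kept at 52 °C, with free enzyme at 0 %, unfolded enzyme at 83.6 % and spent catalyst at 16.4 %, stands above that share, at 70.5 % target.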